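Remarks on the chemistry (one line each):
- Locants follow carotenoid numbering: unprimed atoms belong to the trihydroxylated half, primed atoms to the acetylenic half; TBS = tert-butyldimethylsilyl, TBSO = its ether oxygen.
- Assumption: the SMILES is read as the all-E (3S,5S,6S,3'R) isomer, in which the C3 and C5 hydroxyls are cis and the C6 hydroxyl is trans to both; 1, 6, 9, 14, 20, 28, 31 and 35 are taken as commercial, 20 and 35 as E/Z mixtures.

## Analysis of the target

The target is a C40 xanthophyll, (3S,5S,6S,3'R)-7',8'-didehydro-5,6-dihydro-β,β-carotene-3,5,6,3'-tetrol. Its chain carries eight E double bonds (C7=C8 to C9'=C10') and ends in the C7'≡C8' triple bond, which is attached to the C5'=C6' double bond of a hydroxylated cyclohexene ring. The other end is a cyclohexane ring with three stereocentres: the C3 and C5 hydroxyls are cis, the C6 hydroxyl is trans to both, so the polyene on C6 is cis to O3 and O5. C3' is the only stereocentre of the acetylenic ring. It has the same spatial sense as C3 (the descriptors differ only because O5 changes the priorities), so one chiral ketone can supply both rings, but the rings are too far apart to control each other. Sensitive features are the polyene (light, oxygen, acid), the tertiary allylic C6 hydroxyl, which ionises readily into the chain, and the enyne, whose 9' double bond isomerises easily to 9'Z because the linear alkyne removes the steric preference for E. The hard points are this 9'E bond next to the triple bond, the C5 hydroxyl that must sit syn to O3 but anti to O6, and the union of two labile halves. The strategy rests on the unit C6'–C7'≡C8'–C9': an alkyne flanked by two alkenyl carbons (ring C6' and chain C9') is the rearranged form of a bis-alkenyl ketone plus one carbon.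

## Retrosynthetic reasoning

41 ⇒ 40. Only the two O–Si bonds at O3 and O3' are cut. The secondary hydroxyls have to be masked through enolate, organomagnesium, carbene and ylide chemistry, and silyl ethers can be removed at the end without acid, which the C6 hydroxyl and the polyene would not tolerate.

40 ⇒ 23 + 38. The chain is cut at C15=C15'. This gives two C20 halves of equal size, each carrying the stereocentres of one ring, and puts the convergent step last. The trihydroxylated half is the aldehyde 38 and the acetylenic half the phosphonium salt 23, because making a phosphonium salt requires ionising conditions that the C6 hydroxyl would not survive. The forward reaction is a Wittig olefination through ylide 39. The central bond is the one double bond whose Z isomer reverts thermally.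

23 ⇒ 22 ⇒ 21 ⇒ 19 + 20. The C11'=C12' bond is cut, so the acetylenic half comes from the C15 enynal 19 and the C5 phosphonate 20. Cutting here and not at C9'=C10' keeps every olefination away from the carbon next to the triple bond. The forward sequence is a vinylogous Horner–Wadsworth–Emmons reaction, reduction to the allylic alcohol 22 and salt formation.

19 ⇒ 18. The aldehyde is carried as its diethyl acetal, since a free aldehyde would not survive the nucleophilic diazo reagent of the key step.

18 ⇒ 13 + 14. One alkyne carbon is removed and C6' and C9' are rejoined through a carbonyl group, giving the dienone 13 and the one-carbon reagent 14. The gain is that 13 is far easier to make stereoselectively than the enyne, and that no olefination is needed beside the triple bond. The forward reaction must add the lithiated diazo compound to a crowded carbonyl and let the resulting alkylidene carbene rearrange by a 1,2-alkenyl shift.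

13 ⇒ 11 ⇒ 8 + 9. The C9'=C10' bond is cut as an aldol condensation between the ethyl ketone 8 and the aldehyde 9. In the ketone the E and Z isomers differ clearly in energy, so the 9'E geometry can be fixed under thermodynamic control before any alkyne exists.

8 ⇒ 5 + 6, 5 ⇒ 4, 4 ⇒ 2 ⇒ 1. The C–C bond between the carbonyl and the ethyl group is cut (Weinreb ketone synthesis from 5 and 6), then the C6'–carbonyl bond (carbonylation of the enol triflate 4). The triflate comes from the silylated ketone 2, and 2 from 1, which supplies C3'. The C6 stereocentre of 1 is spent in forming the ring double bond.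

38 ⇒ 36 ⇒ 34 + 35 and 34 ⇒ 32 ⇒ 30 + 31. The chain of the other half is shortened by cutting C11=C12 and then C9=C10, each as a phosphonate olefination followed by reduction of the nitrile. This reaches the C13 ketone 30, where the ring stereochemistry can be set on a short, electron-poor side chain.

30 ⇒ 29. The C5–O bond is cut: the trans-diol is the hydration product of the anti epoxide, with inversion at C5 and retention of the epoxide oxygen at C6. The opening is placed at the enone stage because there C6 cannot stabilise a cation. On a polyene it would ionise at C6 instead.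

29 ⇒ 27 + 28, 27 ⇒ 26 ⇒ 25 ⇒ 24 ⇒ 4. C7=C8 is cut (Wittig reaction of the epoxy aldehyde 27 with ylide 28). The epoxide is then traced to the allylic alcohol 25 by Sharpless asymmetric epoxidation, which sets C5 and C6 under reagent control. Compound 25 comes from the ester 24 and this from the same triflate 4 that serves the acetylenic half, so both rings branch from one intermediate.

## Alternatives that were turned down

Alternative 1: The trihydroxylated ring is built by cycloaddition instead of being taken from the chiral pool.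
- Disconnection: C2–C3 and C1–C6 of that ring are cut, leading back to the hydroxypyrone A1 (3-hydroxy-4-methyl-2H-pyran-2-one) and the enal A2 (2-methylprop-2-enal).
- Forward key step: an amine base converts A1 into its dienolate, which adds across the C=C bond of A2 in a [4+2] reaction. The product is the bridged lactone A3 (4-hydroxy-5,8-dimethyl-3-oxo-2-oxabicyclo[2.2.2]oct-5-ene-8-carbaldehyde). Its lactone oxygen sits on the future C3, the hydroxylated bridgehead is the future C6 and the lactone carbonyl is the future C7.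
- For it: one step forms the carbocycle with the quaternary C1 and the oxygenated C6. The lactone bridge holds O3 and C7 on the same face by construction, which is exactly the C3/C6 relationship of the target. A chiral amine could make the step enantioselective.
- Against it: A3 is still far from the ring. C4=C5 must be hydrated with the new hydroxyl cis to O3, which is the hardest centre and is left open. The formyl group on C1 must be reduced to methyl at a neopentylic position. The lactone must be opened and C7 adjusted for chain extension. The strategy does nothing for C3' or the enyne, so the chiral ketone 1 is needed for the other half anyway.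
- Comparison: A3 is stronger on the C3/C6 relationship, which is enforced by the bridge, whereas the chosen route depends on a facial selectivity in epoxidation (step 14). In exchange the chosen route draws both rings from one intermediate (4), reaches the ring-complete ketone 30 in six steps from 4, and spends its risk on the enyne.

Alternative 2: The triol is made by a tethered epoxide opening.
- Disconnection: the C5–O bond is cut so that the oxygen comes from a carbonate on O3. The precursor is A4, the tert-butyl carbonate of (3S,5R,6S)-5,6-epoxy-3-hydroxy-5,6-dihydro-β-ionone.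
- Forward key step: a boron Lewis acid activates the epoxide, the carbonyl oxygen of the carbonate attacks C5 from the face opposite to the epoxide oxygen, the tert-butyl group is lost, and the 3,5-cyclic carbonate A5 results. C6 keeps the epoxide oxygen as its hydroxyl.
- For it: the nucleophile can only reach C5 and only from the O3 face, so regiochemistry and inversion are both secured by the tether. The ring must place O3 axial for this, which an external nucleophile would avoid. The product is also a protected 3,5-diol.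
- Against it: as the organising idea it leaves the acetylenic half to conventional coupling or olefination, where 9'Z isomers arise. The carbonate cannot be carried through the enolate chemistry that makes 4, so a change of protecting group is needed.
- Comparison: on the triol ring this alternative is stronger than step 17 of the chosen route, which opens the same kind of epoxide with external water and has to rely on the electronic bias of the enone alone. The chosen route offers a single step in place of a five-step detour and the same silyl group on both halves. The tethered opening is kept as the fallback for step 17.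

Alternative 3: The enyne is made by carbometalation and cross-coupling.
- Disconnection: the C9'–CH3 and C10'–C11' bonds are cut, leading to the ring diyne A6 ((4R)-1-(buta-1,3-diyn-1-yl)-4-(TBSO)-2,6,6-trimethylcyclohex-1-ene) and the iododienoate A7 (ethyl (2E,4E)-5-iodo-3-methylpenta-2,4-dienoate).
- Forward key step: zirconium-catalysed methylalumination adds methyl to C9' and aluminium to C10' of A6 in a syn fashion. After transmetalation to zinc, palladium-catalysed Negishi coupling with A7 gives A8, the ethyl ester of the silylated acetylenic C20 acid. A8 is the same compound as 21 of the chosen route.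
- For it: syn addition fixes 9'E stereospecifically, and the geometry of C11'=C12' and C13'=C14' is bought with A7. The sequence reaches the C20 ester in about three steps from 4, against seven in the chosen route (steps 3 to 9). The reaction type is well established.
- Against it: A6 is a terminal conjugated diyne, a class that is unstable and needs a protected butadiyne to make. The methylalumination must distinguish the terminal alkyne from the conjugated internal one. A7 needs its own synthesis. An excess of pyrophoric organoaluminium is used on a polyunsaturated substrate.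
- Comparison: on precedent and on step count this alternative is the stronger plan, and that is acknowledged. The chosen strategy offers in its place cheap one- and two-carbon reagents (6, 9, 14), no polyyne and no organoaluminium, and a 9'E geometry that is settled by equilibration in a ketone, where E and Z differ in energy, before the alkyne exists. It also tests a disconnection of the enyne that olefination and coupling routes do not offer.

Key step: step 7

## Steps

Step 1
Reactants: 1 (4R,6R)-4-hydroxy-2,2,6-trimethylcyclohexanone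
Product: 2 (4R,6R)-4-(TBSO)-2,2,6-trimethylcyclohexanone
Conditions: TBSCl, imidazole, DMF, rt
Reagents that add atoms: tert-butyldimethylsilyl chloride, CC(C)(C)[Si](C)(C)Cl
Why: Silylation of the only hydroxyl under imidazole catalysis (silyl ether formation); C4 and C6 are not involved, and the ether later tolerates enolate, Grignard, carbene and ylide chemistry.

Step 2
Reactants: 2 (4R,6R)-4-(TBSO)-2,2,6-trimethylcyclohexanone
Product: 4 (4R)-4-(TBSO)-2,6,6-trimethylcyclohex-1-en-1-yl trifluoromethanesulfonate, via lithium enolate 3 (not isolated)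
Conditions: LiN(iPr)2, THF, −78 °C; PhNTf2, −78 °C → rt
Reagents that add atoms: N-phenylbis(trifluoromethanesulfonimide), O=S(=O)(N(c1ccccc1)S(=O)(=O)C(F)(F)F)C(F)(F)F
Why: The ketone has a single α-hydrogen (C6), so one enolate forms and is O-sulfonylated (enol triflate formation); the C6 stereocentre is deliberately turned into the sp2 carbon that becomes C5 or C5', and C4 stays R.

Step 3
Reactants: 4 (4R)-4-(TBSO)-2,6,6-trimethylcyclohex-1-en-1-yl trifluoromethanesulfonate
Product: 5 (4R)-4-(TBSO)-N-methoxy-N,2,6,6-tetramethylcyclohex-1-ene-1-carboxamide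
Conditions: Pd(OAc)2 (5 mol %), Xantphos, CO (1 atm), MeNHOMe·HCl, Et3N, toluene, 80 °C
Reagents that add atoms: carbon monoxide, [C-]#[O+]; N,O-dimethylhydroxylamine hydrochloride, CNOC.Cl
Why: Palladium-catalysed aminocarbonylation of a vinyl triflate: oxidative addition to zerovalent palladium, CO insertion and capture of the acylpalladium by the hydroxylamine give the Weinreb amide in one step.

Step 4
Reactants: 5 (4R)-4-(TBSO)-N-methoxy-N,2,6,6-tetramethylcyclohex-1-ene-1-carboxamide; 6 ethylmagnesium bromide
Product: 8 1-[(4R)-4-(TBSO)-2,6,6-trimethylcyclohex-1-en-1-yl]propan-1-one, via magnesium hemiaminal chelate 7 (not isolated)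
Conditions: EtMgBr (3 equiv), THF, 0 °C → 40 °C
Reagents that add atoms: none
Why: Weinreb ketone synthesis: the Grignard reagent adds once and the chelate 7 persists until work-up, so no tertiary alcohol forms; the tetrasubstituted ring double bond is twisted out of conjugation, so conjugate addition is not expected.

Step 5
Reactants: 8 1-[(4R)-4-(TBSO)-2,6,6-trimethylcyclohex-1-en-1-yl]propan-1-one; 9 2,2-diethoxyacetaldehyde
Product: 11 1-[(4R)-4-(TBSO)-2,6,6-trimethylcyclohex-1-en-1-yl]-4,4-diethoxy-3-hydroxy-2-methylbutan-1-one (diastereomer mixture at C2 and C3 of the butanone), via lithium enolate 10 (not isolated)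
Conditions: LiN(iPr)2, THF, −78 °C; 9, −78 °C
Reagents that add atoms: none
Why: Directed aldol addition: the CH2 of the ethyl group is the only α-position of 8, and 9 cannot enolise and is activated by its two α-oxygens; the two new stereocentres are removed in step 6, so their configuration does not matter.

Step 6
Reactants: 11 1-[(4R)-4-(TBSO)-2,6,6-trimethylcyclohex-1-en-1-yl]-4,4-diethoxy-3-hydroxy-2-methylbutan-1-one
Product: 13 (2E)-1-[(4R)-4-(TBSO)-2,6,6-trimethylcyclohex-1-en-1-yl]-4,4-diethoxy-2-methylbut-2-en-1-one, via mesylate 12 (not isolated)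
Conditions: MsCl, Et3N, CH2Cl2, 0 °C; DBU, rt
Reagents that add atoms: none
Why: Mesylation and E1cB elimination through the ketone enolate complete the aldol condensation; the E enone, with the acetal carbon trans to the acyl group, is the thermodynamically preferred isomer and is what enolate-based elimination should deliver, which fixes the future 9'E geometry.

Step 7
Reactants: 13 (2E)-1-[(4R)-4-(TBSO)-2,6,6-trimethylcyclohex-1-en-1-yl]-4,4-diethoxy-2-methylbut-2-en-1-one; 14 (trimethylsilyl)diazomethane
Product: 18 tert-butyl{[(1R)-4-[(3E)-5,5-diethoxy-3-methylpent-3-en-1-yn-1-yl]-3,5,5-trimethylcyclohex-3-en-1-yl]oxy}dimethylsilane, via lithium alkoxide adduct 15 (not isolated), via diazoalkene 16 (not isolated), via alkylidene carbene 17 (not isolated)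
Conditions: Me3SiCHN2, n-BuLi, THF, −78 °C; 13, −78 °C → rt
Reagents that add atoms: none
Why: Lithiated 14 adds to the carbonyl carbon of 13 to give the alkoxide 15; silicon moves from carbon to oxygen and lithium trimethylsilanolate is expelled (Peterson-type elimination), leaving the diazoalkene 16. Loss of N2 on warming gives the alkylidene carbene 17, and a 1,2-shift of one of the two alkenyl groups to the carbene carbon creates C7'≡C8' together with the bond from the new carbon to the migrating group; because both substituents are alkenyl, either shift gives 18. The closest known reaction type is the Colvin rearrangement of aryl and alkenyl ketones, an alkylidene-carbene 1,2-shift of the Fritsch–Buttenberg–Wiechell kind. No ring is closed and no stereocentre is created; C3' is remote, and the C9'=C10' geometry from step 6 is kept because the migrating sp2 carbon moves with retention and that double bond is not part of the reacting centre. The step needs 1,2-addition in place of conjugate addition: 13 has no α-hydrogen, so enolisation by the basic reagent cannot compete, the hard organolithium is used at −78 °C, and C10' is screened by the C19' methyl group and the acetal. It also needs the 1,2-shift to outrun 1,5 C–H insertion: sp2 groups migrate much faster than the carbene inserts into the primary C–H bonds of the ring methyl groups, and the acetal C–H is held away from the carbene by the E double bond.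

Step 8
Reactants: 18 tert-butyl{[(1R)-4-[(3E)-5,5-diethoxy-3-methylpent-3-en-1-yn-1-yl]-3,5,5-trimethylcyclohex-3-en-1-yl]oxy}dimethylsilane
Product: 19 (2E)-5-[(4R)-4-(TBSO)-2,6,6-trimethylcyclohex-1-en-1-yl]-3-methylpent-2-en-4-ynal
Conditions: PPTS (cat.), acetone–H2O (10:1), rt, dark
Reagents that add atoms: water, O
Why: Acetal hydrolysis through an oxocarbenium ion stabilised by the enyne; pyridinium tosylate in wet acetone is mild enough for the secondary silyl ether, and a short reaction time in the dark avoids 9'E to 9'Z isomerisation.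

Step 9
Reactants: 19 (2E)-5-[(4R)-4-(TBSO)-2,6,6-trimethylcyclohex-1-en-1-yl]-3-methylpent-2-en-4-ynal; 20 ethyl 4-(diethoxyphosphoryl)-3-methylbut-2-enoate
Product: 21 ethyl (2E,4E,6E)-9-[(4R)-4-(TBSO)-2,6,6-trimethylcyclohex-1-en-1-yl]-3,7-dimethylnona-2,4,6-trien-8-ynoate
Conditions: 20, n-BuLi, THF–DMPU, −78 °C; 19, −78 → 0 °C
Reagents that add atoms: none
Why: Vinylogous Horner–Wadsworth–Emmons olefination: the lithiated phosphonate reacts at its α-carbon and the stabilised carbanion gives the E bond at C11'=C12'; the 13'E ester should predominate at low temperature with DMPU, and minor 13'Z material is removed by chromatography.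

Step 10
Reactants: 21 ethyl (2E,4E,6E)-9-[(4R)-4-(TBSO)-2,6,6-trimethylcyclohex-1-en-1-yl]-3,7-dimethylnona-2,4,6-trien-8-ynoate
Product: 22 (2E,4E,6E)-9-[(4R)-4-(TBSO)-2,6,6-trimethylcyclohex-1-en-1-yl]-3,7-dimethylnona-2,4,6-trien-8-yn-1-ol
Conditions: iBu2AlH (2.5 equiv), CH2Cl2, −78 °C; aq. KNaC4H4O6 (potassium sodium tartrate)
Reagents that add atoms: none
Why: 1,2-Reduction of the conjugated ester by the aluminium hydride at low temperature; alkyne, polyene and silyl ether are inert.

Step 11
Reactants: 22 (2E,4E,6E)-9-[(4R)-4-(TBSO)-2,6,6-trimethylcyclohex-1-en-1-yl]-3,7-dimethylnona-2,4,6-trien-8-yn-1-ol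
Product: 23 {(2E,4E,6E)-9-[(4R)-4-(TBSO)-2,6,6-trimethylcyclohex-1-en-1-yl]-3,7-dimethylnona-2,4,6-trien-8-yn-1-yl}triphenylphosphonium bromide
Conditions: PPh3·HBr (1.05 equiv), CH2Cl2, 0 °C → rt, dark
Reagents that add atoms: triphenylphosphine hydrobromide, Br.c1ccc(cc1)P(c1ccccc1)c1ccccc1
Why: Ionisation of the polyenylic alcohol gives a delocalised cation that triphenylphosphine captures at the primary terminus (the usual entry to retinyl-type Wittig salts); one equivalent of the phosphonium acid in an aprotic solvent is used to spare the silyl ether.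

Step 12
Reactants: 4 (4R)-4-(TBSO)-2,6,6-trimethylcyclohex-1-en-1-yl trifluoromethanesulfonate
Product: 24 methyl (4R)-4-(TBSO)-2,6,6-trimethylcyclohex-1-ene-1-carboxylate
Conditions: Pd(OAc)2 (5 mol %), PPh3, CO (1 atm), Et3N, MeOH–DMF, 60 °C
Reagents that add atoms: carbon monoxide, [C-]#[O+]; methanol, CO
Why: Palladium-catalysed methoxycarbonylation of the vinyl triflate; the same acylpalladium as in step 3 is trapped by methanol.

Step 13
Reactants: 24 methyl (4R)-4-(TBSO)-2,6,6-trimethylcyclohex-1-ene-1-carboxylate
Product: 25 [(4R)-4-(TBSO)-2,6,6-trimethylcyclohex-1-en-1-yl]methanol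
Conditions: iBu2AlH (2.5 equiv), CH2Cl2, −78 → 0 °C
Reagents that add atoms: none
Why: Hydride reduction of the hindered conjugated ester gives the allylic alcohol needed for hydroxyl-directed epoxidation.

Step 14
Reactants: 25 [(4R)-4-(TBSO)-2,6,6-trimethylcyclohex-1-en-1-yl]methanol
Product: 26 [(1R,4S,6R)-4-(TBSO)-2,2,6-trimethyl-7-oxabicyclo[4.1.0]heptan-1-yl]methanol
Conditions: Ti(OiPr)4 (1 equiv), D-(−)-diethyl tartrate (1.2 equiv), t-BuOOH, 4 Å MS, CH2Cl2, −20 °C
Reagents that add atoms: tert-butyl hydroperoxide, CC(C)(C)OO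
Why: Sharpless asymmetric epoxidation of the tetrasubstituted allylic alcohol under reagent control: with D-(−)-tartrate the oxygen enters the face of C5=C6 from which C5, C1 and the hydroxymethyl carbon appear counter-clockwise around C6, which is the face anti to the C3 silyloxy group. This sets C5 and C6 together, with the epoxide trans to O3.

Step 15
Reactants: 26 [(1R,4S,6R)-4-(TBSO)-2,2,6-trimethyl-7-oxabicyclo[4.1.0]heptan-1-yl]methanol
Product: 27 (1S,4S,6R)-4-(TBSO)-2,2,6-trimethyl-7-oxabicyclo[4.1.0]heptane-1-carbaldehyde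
Conditions: Dess–Martin periodinane, NaHCO3, CH2Cl2, 0 °C → rt
Reagents that add atoms: none
Why: Buffered Dess–Martin oxidation of the primary alcohol; the aldehyde has a quaternary α-carbon and cannot epimerise, and the neutral medium leaves the epoxide closed.

Step 16
Reactants: 27 (1S,4S,6R)-4-(TBSO)-2,2,6-trimethyl-7-oxabicyclo[4.1.0]heptane-1-carbaldehyde; 28 1-(triphenyl-λ5-phosphanylidene)propan-2-one
Product: 29 (3E)-4-[(1S,4S,6R)-4-(TBSO)-2,2,6-trimethyl-7-oxabicyclo[4.1.0]heptan-1-yl]but-3-en-2-one
Conditions: 28 (2 equiv), toluene, 90 °C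
Reagents that add atoms: none
Why: Wittig reaction with a stabilised ylide gives the E enone (C7=C8); the neopentylic aldehyde needs heating, but the neutral conditions leave epoxide and silyl ether intact.

Step 17
Reactants: 29 (3E)-4-[(1S,4S,6R)-4-(TBSO)-2,2,6-trimethyl-7-oxabicyclo[4.1.0]heptan-1-yl]but-3-en-2-one
Product: 30 (3E)-4-[(1S,2S,4S)-4-(TBSO)-1,2-dihydroxy-2,6,6-trimethylcyclohexyl]but-3-en-2-one
Conditions: HClO4 (0.05 M aq.), THF, 0 °C; NaHCO3
Reagents that add atoms: water, O
Why: Acid-catalysed hydration of the epoxide: C6 is neopentylic and its cation would be conjugated with the electron-poor enone, so the C5–O bond is the one that breaks, and water enters C5 anti to the leaving oxygen (borderline A-2 opening). Inversion at C5 gives 5S with the new hydroxyl cis to O3, while C6 keeps the epoxide oxygen (6S); dilute acid at low temperature is chosen so that the secondary silyl ether survives.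

Step 18
Reactants: 30 (3E)-4-[(1S,2S,4S)-4-(TBSO)-1,2-dihydroxy-2,6,6-trimethylcyclohexyl]but-3-en-2-one; 31 diethyl (cyanomethyl)phosphonate
Product: 32 (2E,4E)-5-[(1S,2S,4S)-4-(TBSO)-1,2-dihydroxy-2,6,6-trimethylcyclohexyl]-3-methylpenta-2,4-dienenitrile
Conditions: 31 (3.2 equiv), NaH (3 equiv), THF, 0 °C; 30, rt → 45 °C
Reagents that add atoms: none
Why: Horner–Wadsworth–Emmons olefination of the methyl ketone with the preformed sodium phosphonate (no free hydride, so the tertiary hydroxyls stay protonated); the 9E nitrile is expected as the main isomer and the 9Z isomer is separated.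

Step 19
Reactants: 32 (2E,4E)-5-[(1S,2S,4S)-4-(TBSO)-1,2-dihydroxy-2,6,6-trimethylcyclohexyl]-3-methylpenta-2,4-dienenitrile
Product: 34 (2E,4E)-5-[(1S,2S,4S)-4-(TBSO)-1,2-dihydroxy-2,6,6-trimethylcyclohexyl]-3-methylpenta-2,4-dienal, via aluminium aldimine 33 (not isolated)
Conditions: iBu2AlH (4 equiv), CH2Cl2, −78 °C; wet SiO2, 0 °C
Reagents that add atoms: water, O
Why: The aluminium hydride adds once to the nitrile and the N-aluminio imine is hydrolysed on work-up to the aldehyde; the hydroxyls consume reagent as aluminium alkoxides, hence the excess, and the nearly neutral silica work-up protects the allylic tertiary alcohol.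

Step 20
Reactants: 34 (2E,4E)-5-[(1S,2S,4S)-4-(TBSO)-1,2-dihydroxy-2,6,6-trimethylcyclohexyl]-3-methylpenta-2,4-dienal; 35 diethyl (3-cyano-2-methylprop-2-en-1-yl)phosphonate
Product: 36 (2E,4E,6E,8E)-9-[(1S,2S,4S)-4-(TBSO)-1,2-dihydroxy-2,6,6-trimethylcyclohexyl]-3,7-dimethylnona-2,4,6,8-tetraenenitrile
Conditions: 35 (2.2 equiv), NaH (2 equiv), THF, 0 °C; 34, 0 °C → rt
Reagents that add atoms: none
Why: Second vinylogous Horner–Wadsworth–Emmons olefination, forming C11=C12 as the E alkene; the 13E nitrile should predominate and minor 13Z material is removed.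

Step 21
Reactants: 36 (2E,4E,6E,8E)-9-[(1S,2S,4S)-4-(TBSO)-1,2-dihydroxy-2,6,6-trimethylcyclohexyl]-3,7-dimethylnona-2,4,6,8-tetraenenitrile
Product: 38 (2E,4E,6E,8E)-9-[(1S,2S,4S)-4-(TBSO)-1,2-dihydroxy-2,6,6-trimethylcyclohexyl]-3,7-dimethylnona-2,4,6,8-tetraenal, via aluminium aldimine 37 (not isolated)
Conditions: iBu2AlH (4 equiv), CH2Cl2, −78 °C; wet SiO2, 0 °C, dark
Reagents that add atoms: water, O
Why: As in step 19, partial reduction of the conjugated nitrile and hydrolysis of the aluminium imine give the aldehyde without touching the silyl ether or the diol.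

Step 22
Reactants: 23 {(2E,4E,6E)-9-[(4R)-4-(TBSO)-2,6,6-trimethylcyclohex-1-en-1-yl]-3,7-dimethylnona-2,4,6-trien-8-yn-1-yl}triphenylphosphonium bromide; 38 (2E,4E,6E,8E)-9-[(1S,2S,4S)-4-(TBSO)-1,2-dihydroxy-2,6,6-trimethylcyclohexyl]-3,7-dimethylnona-2,4,6,8-tetraenal
Product: 40 (all-E,3S,5S,6S,3'R)-3,3'-bis(TBSO)-7',8'-didehydro-5,6-dihydro-β,β-carotene-5,6-diol, via phosphorus ylide 39 (not isolated)
Conditions: NaOMe, MeOH–CH2Cl2, 0 °C → rt; then heptane, 80 °C, dark
Reagents that add atoms: none
Why: Wittig reaction of the conjugated ylide with the tetraenal forms C15=C15'; methoxide does not deprotonate the tertiary alcohols and leaves the silyl ethers. The 15Z isomer that accompanies the product is the least hindered cis bond of the chain and should revert to E on brief heating, which is kept short so that 9'E is not disturbed.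

Step 23
Reactants: 40 (all-E,3S,5S,6S,3'R)-3,3'-bis(TBSO)-7',8'-didehydro-5,6-dihydro-β,β-carotene-5,6-diol
Product: 41 (all-E,3S,5S,6S,3'R)-7',8'-didehydro-5,6-dihydro-β,β-carotene-3,5,6,3'-tetrol (CNP0160593.1)
Conditions: Bu4NF (3 equiv), AcOH (3 equiv), THF, rt, dark
Reagents that add atoms: none
Why: Fluoride cleaves both secondary silyl ethers; buffering with acetic acid keeps the medium near neutral, which the polyene, the enyne and the tertiary allylic C6 hydroxyl tolerate.

## Compound list

1 | (4R,6R)-4-hydroxy-2,2,6-trimethylcyclohexanone (actinol) | O=C1C(C)(C)C[C@H](O)C[C@H]1C | starting material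
2 | (4R,6R)-4-(TBSO)-2,2,6-trimethylcyclohexanone | O=C1C(C)(C)C[C@H](O[Si](C)(C)C(C)(C)C)C[C@H]1C | intermediate
3 | lithium enolate of 2 | CC1=C(O[Li])C(C)(C)C[C@H](O[Si](C)(C)C(C)(C)C)C1 | intermediate
4 | (4R)-4-(TBSO)-2,6,6-trimethylcyclohex-1-en-1-yl trifluoromethanesulfonate | CC1=C(OS(=O)(=O)C(F)(F)F)C(C)(C)C[C@H](O[Si](C)(C)C(C)(C)C)C1 | intermediate
5 | (4R)-4-(TBSO)-N-methoxy-N,2,6,6-tetramethylcyclohex-1-ene-1-carboxamide | CC1=C(C(=O)N(C)OC)C(C)(C)C[C@H](O[Si](C)(C)C(C)(C)C)C1 | intermediate
6 | ethylmagnesium bromide | CC[Mg]Br | starting material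
7 | magnesium hemiaminal chelate from 5 and 6 (carbinol carbon unspecified) | CC1=C(C(CC)(O[Mg]Br)N(C)OC)C(C)(C)C[C@H](O[Si](C)(C)C(C)(C)C)C1 | intermediate
8 | 1-[(4R)-4-(TBSO)-2,6,6-trimethylcyclohex-1-en-1-yl]propan-1-one | CC1=C(C(=O)CC)C(C)(C)C[C@H](O[Si](C)(C)C(C)(C)C)C1 | intermediate
9 | 2,2-diethoxyacetaldehyde | CCOC(OCC)C=O | starting material
10 | lithium enolate of 8 | CC1=C(C(O[Li])=CC)C(C)(C)C[C@H](O[Si](C)(C)C(C)(C)C)C1 | intermediate
11 | 1-[(4R)-4-(TBSO)-2,6,6-trimethylcyclohex-1-en-1-yl]-4,4-diethoxy-3-hydroxy-2-methylbutan-1-one (diastereomer mixture) | CC1=C(C(=O)C(C)C(O)C(OCC)OCC)C(C)(C)C[C@H](O[Si](C)(C)C(C)(C)C)C1 | intermediate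
12 | methanesulfonate of 11 | CC1=C(C(=O)C(C)C(OS(C)(=O)=O)C(OCC)OCC)C(C)(C)C[C@H](O[Si](C)(C)C(C)(C)C)C1 | intermediate
13 | (2E)-1-[(4R)-4-(TBSO)-2,6,6-trimethylcyclohex-1-en-1-yl]-4,4-diethoxy-2-methylbut-2-en-1-one | CC1=C(C(=O)/C(C)=C/C(OCC)OCC)C(C)(C)C[C@H](O[Si](C)(C)C(C)(C)C)C1 | intermediate
14 | (trimethylsilyl)diazomethane | C[Si](C)(C)C=[N+]=[N-] | starting material
15 | lithium alkoxide from addition of lithiated 14 to 13 (carbinol carbon unspecified) | CC1=C(C(O[Li])(C(=[N+]=[N-])[Si](C)(C)C)/C(C)=C/C(OCC)OCC)C(C)(C)C[C@H](O[Si](C)(C)C(C)(C)C)C1 | intermediate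
16 | diazoalkene from 15 | CC1=C(C(=C=[N+]=[N-])/C(C)=C/C(OCC)OCC)C(C)(C)C[C@H](O[Si](C)(C)C(C)(C)C)C1 | intermediate
17 | alkylidene carbene from 16 | CC1=C(C(=[C])/C(C)=C/C(OCC)OCC)C(C)(C)C[C@H](O[Si](C)(C)C(C)(C)C)C1 | intermediate
18 | tert-butyl{[(1R)-4-[(3E)-5,5-diethoxy-3-methylpent-3-en-1-yn-1-yl]-3,5,5-trimethylcyclohex-3-en-1-yl]oxy}dimethylsilane | CC1=C(C#C/C(C)=C/C(OCC)OCC)C(C)(C)C[C@H](O[Si](C)(C)C(C)(C)C)C1 | intermediate
19 | (2E)-5-[(4R)-4-(TBSO)-2,6,6-trimethylcyclohex-1-en-1-yl]-3-methylpent-2-en-4-ynal | CC1=C(C#C/C(C)=C/C=O)C(C)(C)C[C@H](O[Si](C)(C)C(C)(C)C)C1 | intermediate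
20 | ethyl 4-(diethoxyphosphoryl)-3-methylbut-2-enoate (E/Z mixture) | CCOC(=O)C=C(C)CP(=O)(OCC)OCC | starting material
21 | ethyl (2E,4E,6E)-9-[(4R)-4-(TBSO)-2,6,6-trimethylcyclohex-1-en-1-yl]-3,7-dimethylnona-2,4,6-trien-8-ynoate | CC1=C(C#C/C(C)=C/C=C/C(C)=C/C(=O)OCC)C(C)(C)C[C@H](O[Si](C)(C)C(C)(C)C)C1 | intermediate
22 | (2E,4E,6E)-9-[(4R)-4-(TBSO)-2,6,6-trimethylcyclohex-1-en-1-yl]-3,7-dimethylnona-2,4,6-trien-8-yn-1-ol | CC1=C(C#C/C(C)=C/C=C/C(C)=C/CO)C(C)(C)C[C@H](O[Si](C)(C)C(C)(C)C)C1 | intermediate
23 | {(2E,4E,6E)-9-[(4R)-4-(TBSO)-2,6,6-trimethylcyclohex-1-en-1-yl]-3,7-dimethylnona-2,4,6-trien-8-yn-1-yl}triphenylphosphonium bromide | CC1=C(C#C/C(C)=C/C=C/C(C)=C/C[P+](c2ccccc2)(c2ccccc2)c2ccccc2)C(C)(C)C[C@H](O[Si](C)(C)C(C)(C)C)C1.[Br-] | intermediate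
24 | methyl (4R)-4-(TBSO)-2,6,6-trimethylcyclohex-1-ene-1-carboxylate | CC1=C(C(=O)OC)C(C)(C)C[C@H](O[Si](C)(C)C(C)(C)C)C1 | intermediate
25 | [(4R)-4-(TBSO)-2,6,6-trimethylcyclohex-1-en-1-yl]methanol | CC1=C(CO)C(C)(C)C[C@H](O[Si](C)(C)C(C)(C)C)C1 | intermediate
26 | [(1R,4S,6R)-4-(TBSO)-2,2,6-trimethyl-7-oxabicyclo[4.1.0]heptan-1-yl]methanol | OC[C@]12C(C)(C)C[C@H](O[Si](C)(C)C(C)(C)C)C[C@@]1(C)O2 | intermediate
27 | (1S,4S,6R)-4-(TBSO)-2,2,6-trimethyl-7-oxabicyclo[4.1.0]heptane-1-carbaldehyde | O=C[C@]12C(C)(C)C[C@H](O[Si](C)(C)C(C)(C)C)C[C@@]1(C)O2 | intermediate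
28 | 1-(triphenyl-λ5-phosphanylidene)propan-2-one | CC(=O)C=P(c1ccccc1)(c1ccccc1)c1ccccc1 | starting material
29 | (3E)-4-[(1S,4S,6R)-4-(TBSO)-2,2,6-trimethyl-7-oxabicyclo[4.1.0]heptan-1-yl]but-3-en-2-one | CC(=O)/C=C/[C@]12C(C)(C)C[C@H](O[Si](C)(C)C(C)(C)C)C[C@@]1(C)O2 | intermediate
30 | (3E)-4-[(1S,2S,4S)-4-(TBSO)-1,2-dihydroxy-2,6,6-trimethylcyclohexyl]but-3-en-2-one | CC(=O)/C=C/[C@]1(O)C(C)(C)C[C@H](O[Si](C)(C)C(C)(C)C)C[C@]1(C)O | intermediate
31 | diethyl (cyanomethyl)phosphonate | CCOP(=O)(CC#N)OCC | starting material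
32 | (2E,4E)-5-[(1S,2S,4S)-4-(TBSO)-1,2-dihydroxy-2,6,6-trimethylcyclohexyl]-3-methylpenta-2,4-dienenitrile | N#C/C=C(C)/C=C/[C@]1(O)C(C)(C)C[C@H](O[Si](C)(C)C(C)(C)C)C[C@]1(C)O | intermediate
33 | N,O,O-tris(diisobutylaluminio) aldimine from 32 | CC(C)C[Al](CC(C)C)N=C/C=C(C)/C=C/[C@]1(O[Al](CC(C)C)CC(C)C)C(C)(C)C[C@H](O[Si](C)(C)C(C)(C)C)C[C@]1(C)O[Al](CC(C)C)CC(C)C | intermediate
34 | (2E,4E)-5-[(1S,2S,4S)-4-(TBSO)-1,2-dihydroxy-2,6,6-trimethylcyclohexyl]-3-methylpenta-2,4-dienal | O=C/C=C(C)/C=C/[C@]1(O)C(C)(C)C[C@H](O[Si](C)(C)C(C)(C)C)C[C@]1(C)O | intermediate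
35 | diethyl (3-cyano-2-methylprop-2-en-1-yl)phosphonate (E/Z mixture) | CCOP(=O)(CC(C)=CC#N)OCC | starting material
36 | (2E,4E,6E,8E)-9-[(1S,2S,4S)-4-(TBSO)-1,2-dihydroxy-2,6,6-trimethylcyclohexyl]-3,7-dimethylnona-2,4,6,8-tetraenenitrile | N#C/C=C(C)/C=C/C=C(C)/C=C/[C@]1(O)C(C)(C)C[C@H](O[Si](C)(C)C(C)(C)C)C[C@]1(C)O | intermediate
37 | N,O,O-tris(diisobutylaluminio) aldimine from 36 | CC(C)C[Al](CC(C)C)N=C/C=C(C)/C=C/C=C(C)/C=C/[C@]1(O[Al](CC(C)C)CC(C)C)C(C)(C)C[C@H](O[Si](C)(C)C(C)(C)C)C[C@]1(C)O[Al](CC(C)C)CC(C)C | intermediate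
38 | (2E,4E,6E,8E)-9-[(1S,2S,4S)-4-(TBSO)-1,2-dihydroxy-2,6,6-trimethylcyclohexyl]-3,7-dimethylnona-2,4,6,8-tetraenal | O=C/C=C(C)/C=C/C=C(C)/C=C/[C@]1(O)C(C)(C)C[C@H](O[Si](C)(C)C(C)(C)C)C[C@]1(C)O | intermediate
39 | ylide from 23 | CC1=C(C#C/C(C)=C/C=C/C(C)=C/C=P(c2ccccc2)(c2ccccc2)c2ccccc2)C(C)(C)C[C@H](O[Si](C)(C)C(C)(C)C)C1 | intermediate
40 | (all-E,3S,5S,6S,3'R)-3,3'-bis(TBSO)-7',8'-didehydro-5,6-dihydro-β,β-carotene-5,6-diol | CC1=C(C#C/C(C)=C/C=C/C(C)=C/C=C/C=C(C)/C=C/C=C(C)/C=C/[C@]2(O)C(C)(C)C[C@H](O[Si](C)(C)C(C)(C)C)C[C@]2(C)O)C(C)(C)C[C@H](O[Si](C)(C)C(C)(C)C)C1 | intermediate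
41 | (all-E,3S,5S,6S,3'R)-7',8'-didehydro-5,6-dihydro-β,β-carotene-3,5,6,3'-tetrol | CC1=C(C#C/C(C)=C/C=C/C(C)=C/C=C/C=C(C)/C=C/C=C(C)/C=C/[C@]2(O)C(C)(C)C[C@H](O)C[C@]2(C)O)C(C)(C)C[C@H](O)C1 | target

## Step count and least certain steps

Total: 23 steps. Longest linear sequence: 14 steps (1, 2, 12 to 23); the acetylenic branch (1 to 11, 22, 23) has 13.

Step 7 (key step). The lithiated diazo reagent may add to C10' in conjugate fashion and close to a pyrazoline, because the carbonyl of 13 is flanked by two fully substituted sp2 carbons. Alternatively the carbene may insert into a methyl C–H bond of the ring before the alkenyl group migrates. Fallback: the route is left at the triflate 4, which is joined by Sonogashira coupling (PdCl2(PPh3)2, CuI, iPr2NH, THF, rt) to commercial (2E)-3-methylpent-2-en-4-yn-1-ol F1 to give (2E)-5-[(4R)-4-(TBSO)-2,6,6-trimethylcyclohex-1-en-1-yl]-3-methylpent-2-en-4-yn-1-ol F2. Oxidation with MnO2 (CH2Cl2, rt) rejoins the route at 19. The 9'E geometry is then bought with F1 and has to be defended against the metal catalysts, which is the weakness the ketone route was meant to remove.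

Step 17. The approach of water to C5 is syn to the C3 silyloxy group and requires an unfavourable ring conformation. The opening may therefore take on SN1 character, with loss of facial control at C5, proton loss to allylic alcohols, ring contraction by a 1,2-shift, or loss of the silyl ether. Fallback: starting from 29, the silyl ether is cleaved (Bu4NF, THF) to (3S,5R,6S)-5,6-epoxy-3-hydroxy-5,6-dihydro-β-ionone F5. Acylation (Boc2O, DMAP, CH2Cl2) gives its tert-butyl carbonate F6. BF3·OEt2 (CH2Cl2, −78 °C) then delivers the carbonate oxygen to C5 with inversion and gives the 3,5-cyclic carbonate of (3S,5S,6S)-3,5,6-trihydroxy-5,6-dihydro-β-ionone F7. F6 and F7 are the compounds called A4 and A5 above. Methanolysis (K2CO3, MeOH) gives (3E)-4-[(1S,2S,4S)-1,2,4-trihydroxy-2,6,6-trimethylcyclohexyl]but-3-en-2-one F8, and selective silylation of the secondary hydroxyl (TBSCl, imidazole, DMF) returns to 30. If only the silyl ether is lost in step 17, the product is F8 and the last operation alone suffices.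

Step 4. The Grignard reagent may act as a base on the N-methoxy group (loss of formaldehyde to the N-methyl amide) or fail to add, because the amide carbonyl sits between a quaternary carbon and a substituted alkene carbon. Fallback: starting from the allylic alcohol 25 of the other branch, oxidation with MnO2 (CH2Cl2) gives (4R)-4-(TBSO)-2,6,6-trimethylcyclohex-1-ene-1-carbaldehyde F3. Addition of 6 (THF, 0 °C) gives 1-[(4R)-4-(TBSO)-2,6,6-trimethylcyclohex-1-en-1-yl]propan-1-ol F4, and Dess–Martin oxidation returns to 8.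

Step 14. Epoxidation of the crowded tetrasubstituted double bond may be slow, and the intrinsic facial bias of the ring may oppose the tartrate, which would lower the anti selectivity.

Step 11. The acid may cleave the silyl ether, or phosphorus may be captured at an internal position of the delocalised cation. Partial silyl loss is tolerable, because the Wittig reaction accepts a free hydroxyl and step 23 converges, but it makes 23 ill-defined. Fallback: starting from 22, a Mitsunobu reaction with 2-mercaptobenzothiazole (PPh3, DIAD, THF) gives 2-{[(2E,4E,6E)-9-[(4R)-4-(TBSO)-2,6,6-trimethylcyclohex-1-en-1-yl]-3,7-dimethylnona-2,4,6-trien-8-yn-1-yl]sulfanyl}-1,3-benzothiazole F9. Oxidation ((NH4)6Mo7O24, H2O2, EtOH, 0 °C) gives the corresponding sulfone F10. Julia–Kocienski olefination with 38 (LiN(SiMe3)2, THF, −78 °C, base added to the mixture of both partners), followed by the same brief heating, returns to 40.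

## Further compounds

F1 | step 7 | (2E)-3-methylpent-2-en-4-yn-1-ol | C#C/C(C)=C/CO
F2 | step 7 | (2E)-5-[(4R)-4-(TBSO)-2,6,6-trimethylcyclohex-1-en-1-yl]-3-methylpent-2-en-4-yn-1-ol | CC1=C(C#C/C(C)=C/CO)C(C)(C)C[C@H](O[Si](C)(C)C(C)(C)C)C1
F3 | step 4 | (4R)-4-(TBSO)-2,6,6-trimethylcyclohex-1-ene-1-carbaldehyde | CC1=C(C=O)C(C)(C)C[C@H](O[Si](C)(C)C(C)(C)C)C1
F4 | step 4 | 1-[(4R)-4-(TBSO)-2,6,6-trimethylcyclohex-1-en-1-yl]propan-1-ol (both carbinol epimers) | CC1=C(C(O)CC)C(C)(C)C[C@H](O[Si](C)(C)C(C)(C)C)C1
F5 | step 17 | (3E)-4-[(1S,4S,6R)-4-hydroxy-2,2,6-trimethyl-7-oxabicyclo[4.1.0]heptan-1-yl]but-3-en-2-one | CC(=O)/C=C/[C@]12C(C)(C)C[C@H](O)C[C@@]1(C)O2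
F6 | step 17 | tert-butyl carbonate of F5 at O3 | CC(=O)/C=C/[C@]12C(C)(C)C[C@H](OC(=O)OC(C)(C)C)C[C@@]1(C)O2
F7 | step 17 | 3,5-cyclic carbonate of (3S,5S,6S)-3,5,6-trihydroxy-5,6-dihydro-β-ionone | CC(=O)/C=C/[C@]1(O)C(C)(C)C[C@H]2C[C@]1(C)OC(=O)O2
F8 | step 17 | (3E)-4-[(1S,2S,4S)-1,2,4-trihydroxy-2,6,6-trimethylcyclohexyl]but-3-en-2-one | CC(=O)/C=C/[C@]1(O)C(C)(C)C[C@H](O)C[C@]1(C)O
F9 | step 11 | 2-{[(2E,4E,6E)-9-[(4R)-4-(TBSO)-2,6,6-trimethylcyclohex-1-en-1-yl]-3,7-dimethylnona-2,4,6-trien-8-yn-1-yl]sulfanyl}-1,3-benzothiazole | CC1=C(C#C/C(C)=C/C=C/C(C)=C/CSc2nc3ccccc3s2)C(C)(C)C[C@H](O[Si](C)(C)C(C)(C)C)C1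
F10 | step 11 | 2-{[(2E,4E,6E)-9-[(4R)-4-(TBSO)-2,6,6-trimethylcyclohex-1-en-1-yl]-3,7-dimethylnona-2,4,6-trien-8-yn-1-yl]sulfonyl}-1,3-benzothiazole | CC1=C(C#C/C(C)=C/C=C/C(C)=C/CS(=O)(=O)c2nc3ccccc3s2)C(C)(C)C[C@H](O[Si](C)(C)C(C)(C)C)C1
A1 | alternative 1 | 3-hydroxy-4-methyl-2H-pyran-2-one | CC1=C(O)C(=O)OC=C1
A2 | alternative 1 | 2-methylprop-2-enal | CC(=C)C=O
A3 | alternative 1 | 4-hydroxy-5,8-dimethyl-3-oxo-2-oxabicyclo[2.2.2]oct-5-ene-8-carbaldehyde (C8 epimers unspecified) | O=C1O[C@@H]2C=C(C)[C@@]1(O)C(C)(C=O)C2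
A4 | alternative 2 | tert-butyl carbonate of (3S,5R,6S)-5,6-epoxy-3-hydroxy-5,6-dihydro-β-ionone | CC(=O)/C=C/[C@]12C(C)(C)C[C@H](OC(=O)OC(C)(C)C)C[C@@]1(C)O2
A5 | alternative 2 | 3,5-cyclic carbonate of (3S,5S,6S)-3,5,6-trihydroxy-5,6-dihydro-β-ionone | CC(=O)/C=C/[C@]1(O)C(C)(C)C[C@H]2C[C@]1(C)OC(=O)O2
A6 | alternative 3 | (4R)-1-(buta-1,3-diyn-1-yl)-4-(TBSO)-2,6,6-trimethylcyclohex-1-ene | CC1=C(C#CC#C)C(C)(C)C[C@H](O[Si](C)(C)C(C)(C)C)C1
A7 | alternative 3 | ethyl (2E,4E)-5-iodo-3-methylpenta-2,4-dienoate | CCOC(=O)/C=C(C)/C=C/I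
A8 | alternative 3 | ethyl (2E,4E,6E)-9-[(4R)-4-(TBSO)-2,6,6-trimethylcyclohex-1-en-1-yl]-3,7-dimethylnona-2,4,6-trien-8-ynoate | CC1=C(C#C/C(C)=C/C=C/C(C)=C/C(=O)OCC)C(C)(C)C[C@H](O[Si](C)(C)C(C)(C)C)C1
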